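## Retrosynthetic overview

- The target comes from the 2,5-dimethoxyquinone by selective acid hydrolysis of the methoxy group next to the side chain; the quinone comes from the tetramethoxyarene acetate by CAN oxidation.
- Key disconnection: the C2–OAc bond at the stereocentre, made by enantioselective anti-Markovnikov addition of acetic acid across an (E)-aryl alkene. This step forms the C–O bond and sets (R) together.
- The aryl alkene comes from 1,2,4,5-tetramethoxybenzene (lithiation) and tridecanal, followed by dehydration.
- No ring is built: the six-membered ring is bought as the arene and only oxidised to the quinone in the last two steps.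

Assumption: the stereocentre is (R) (OAc > CH2-ring > undecyl > H). Which antipode of the chiral phosphate gives (R) in step 2 is fixed by a first screen.

## Route

**Step 1**
Reactants: 1 1,2,4,5-tetramethoxybenzene; 2 tridecanal
Product: 5 (E)-1-(2,3,5,6-tetramethoxyphenyl)tridec-1-ene, via aryllithium 3 (not isolated), via benzylic alcohol 4 (not isolated)
Conditions: n-BuLi (1.05 equiv), THF, 0 °C; 2, −78 → 0 °C; then TsOH·H2O (1.3 equiv), PhMe, 90 °C (THF distilled off)
Reagents that add atoms: none
Why: Directed ortho-lithiation of 1 at the position flanked by two OMe groups (both free positions are equivalent), 1,2-addition to the aldehyde and acid-catalysed E1 dehydration through the o,o'-dimethoxybenzylic cation give the conjugated E-alkene; the carbinol centre of 4 is erased.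

**Step 2**
Reactants: 5 (E)-1-(2,3,5,6-tetramethoxyphenyl)tridec-1-ene
Product: 6 (2R)-1-(2,3,5,6-tetramethoxyphenyl)tridecan-2-yl acetate
Conditions: [3,6-t-Bu2-9-mesityl-10-phenylacridinium][TRIP phosphate] (5 mol %, preformed ion pair of the required handedness), (PhS)2 (10 mol %), AcOH (5 equiv), PhCF3, 450 nm LEDs, −20 °C
Reagents that add atoms: acetic acid, CC(=O)O
Why: Proposed new method: the excited acridinium oxidises 5 to its alkene radical cation, which in non-polar PhCF3 stays ion-paired to the chiral phosphate; the phosphate holds AcOH as a hydrogen-bonded heterodimer and delivers its carbonyl oxygen to one face of C2 (the carbon remote from the ring, giving the benzylic radical) while taking up the proton, so the C2–O bond and the (R) centre form in the enantio-determining step; PhSH formed in situ then gives H to C1 (which becomes CH2 and needs no control), and PhS• re-oxidises the acridine radical; the reaction is an addition with no co-product, and any Z-alkene converges because the radical cation rotates freely; closest known reaction types are the racemic acridinium/thiol photoredox anti-Markovnikov hydroacyloxylation of β-alkylstyrenes, chiral-counteranion-directed reactions of styrene radical cations, and carboxylic acid–chiral phosphoric acid heterodimer ring openings.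

**Step 3**
Reactants: 6 (2R)-1-(2,3,5,6-tetramethoxyphenyl)tridecan-2-yl acetate
Product: 7 (2R)-1-(2,5-dimethoxy-3,6-dioxocyclohexa-1,4-dien-1-yl)tridecan-2-yl acetate
Conditions: CAN (2.5 equiv), MeCN/H2O 2:1, 0 °C, 30 min
Reagents that add atoms: water, O
Why: CAN oxidative demethylation of a p-dimethoxyarene (two single-electron oxidations, water attacks the ipso carbons, MeOH leaves); either para pair of OMe groups gives the same 2,5-dimethoxy-1,4-benzoquinone, and the acetate and the non-benzylic stereocentre are untouched at 0 °C.

**Step 4**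
Reactants: 7 (2R)-1-(2,5-dimethoxy-3,6-dioxocyclohexa-1,4-dien-1-yl)tridecan-2-yl acetate
Product: 8 (2R)-1-(2-hydroxy-5-methoxy-3,6-dioxocyclohexa-1,4-dien-1-yl)tridecan-2-yl acetate
Conditions: 70% aq. HClO4, CH2Cl2, 0 °C → rt, 3 h
Reagents that add atoms: water, O
Why: Acid-catalysed hydrolysis of a vinylogous ester (addition–elimination of water): the C2 methoxy wedged between the side chain and the carbonyl is twisted out of conjugation and is the one replaced, the known selectivity of 3-alkyl-2,5-dimethoxy-1,4-benzoquinones, while the ordinary secondary acetate hydrolyses more slowly in cold acid; the stereocentre is not involved.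

## Compound list

1 | 1,2,4,5-tetramethoxybenzene | COc1cc(OC)c(OC)cc1OC | starting material
2 | tridecanal | CCCCCCCCCCCCC=O | starting material
3 | (2,3,5,6-tetramethoxyphenyl)lithium | [Li]c1c(OC)c(OC)cc(OC)c1OC | intermediate (not isolated)
4 | rac-1-(2,3,5,6-tetramethoxyphenyl)tridecan-1-ol | CCCCCCCCCCCCC(O)c1c(OC)c(OC)cc(OC)c1OC | intermediate (not isolated)
5 | (E)-1-(2,3,5,6-tetramethoxyphenyl)tridec-1-ene | CCCCCCCCCCC/C=C/c1c(OC)c(OC)cc(OC)c1OC | intermediate
6 | (2R)-1-(2,3,5,6-tetramethoxyphenyl)tridecan-2-yl acetate | CCCCCCCCCCC[C@H](Cc1c(OC)c(OC)cc(OC)c1OC)OC(C)=O | intermediate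
7 | (2R)-1-(2,5-dimethoxy-3,6-dioxocyclohexa-1,4-dien-1-yl)tridecan-2-yl acetate | CCCCCCCCCCC[C@H](CC1=C(OC)C(=O)C=C(OC)C1=O)OC(C)=O | intermediate
8 | (2R)-1-(2-hydroxy-5-methoxy-3,6-dioxocyclohexa-1,4-dien-1-yl)tridecan-2-yl acetate | CCCCCCCCCCC[C@H](CC1=C(O)C(=O)C=C(OC)C1=O)OC(C)=O | target

## Step count and risks

Total step count: 4. Longest linear sequence: 4.

**Step 2 (the proposed new step).** Risks are low ee from AcOH adding to radical cation that is not ion-paired, a sluggish arene-centred radical cation, and [2+2] dimerisation. The fallback uses known chemistry and sets out from 5. Shi epoxidation (D-fructose-derived ketone, Oxone, K2CO3, MeCN/dimethoxymethane/buffer pH 10.5, 0 °C) gives (2R,3R)-2-(2,3,5,6-tetramethoxyphenyl)-3-undecyloxirane F1, which fixes the C2–O bond and its configuration. Hydrogenolysis (H2, Pd/C, EtOAc, trace Et3N) cleaves only the benzylic C–O bond and gives (2R)-1-(2,3,5,6-tetramethoxyphenyl)tridecan-2-ol F2 with retention at C2. Acetylation (Ac2O, Et3N, DMAP, CH2Cl2) comes back to the route at 6.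

**Step 4.** Risks are partial loss of the side-chain acetate in perchloric acid or incomplete selectivity between the two methoxy groups. The fallback sets out from 7 and removes both methyl groups, then puts one back. Hydrolysis with 2 M NaOH in EtOH at 60 °C followed by HCl gives 2,5-dihydroxy-3-[(2R)-2-hydroxytridecyl]-1,4-benzoquinone F3. Acid-catalysed etherification (MeOH, cat. H2SO4, reflux) methylates the unhindered hydroxyl remote from the side chain and gives 2-hydroxy-3-[(2R)-2-hydroxytridecyl]-5-methoxy-1,4-benzoquinone F4. Ac2O/pyridine gives (2R)-1-(2-acetoxy-5-methoxy-3,6-dioxocyclohexa-1,4-dien-1-yl)tridecan-2-yl acetate F5. Its labile quinonyl acetate (a vinylogous anhydride) is cleaved selectively with NaHCO3 in MeOH/H2O at 0 °C, which comes back at 8.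

**Step 1.** Risks are enolisation of the aldehyde by the hindered aryllithium and acid-induced oligomerisation during the one-pot dehydration. The fallback sets out from 1. Lithiation (n-BuLi, THF) and quenching with I2 give 3-iodo-1,2,4,5-tetramethoxybenzene F6. Separately, commercial 1-tridecyne is hydroborated with pinacolborane (cat. Cp2ZrHCl) to (E)-tridec-1-en-1-ylboronic acid pinacol ester F7. Suzuki–Miyaura coupling of the two (Pd(OAc)2/SPhos, K3PO4, PhMe/H2O, 80 °C) comes back at 5 with the E geometry fixed by the syn-hydroboration.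

## Further compounds

F1 | step 2 | (2R,3R)-2-(2,3,5,6-tetramethoxyphenyl)-3-undecyloxirane | CCCCCCCCCCC[C@H]1O[C@@H]1c1c(OC)c(OC)cc(OC)c1OC
F2 | step 2 | (2R)-1-(2,3,5,6-tetramethoxyphenyl)tridecan-2-ol | CCCCCCCCCCC[C@H](Cc1c(OC)c(OC)cc(OC)c1OC)O
F3 | step 4 | 2,5-dihydroxy-3-[(2R)-2-hydroxytridecyl]-1,4-benzoquinone | CCCCCCCCCCC[C@H](CC1=C(O)C(=O)C=C(O)C1=O)O
F4 | step 4 | 2-hydroxy-3-[(2R)-2-hydroxytridecyl]-5-methoxy-1,4-benzoquinone | CCCCCCCCCCC[C@H](CC1=C(O)C(=O)C=C(OC)C1=O)O
F5 | step 4 | (2R)-1-(2-acetoxy-5-methoxy-3,6-dioxocyclohexa-1,4-dien-1-yl)tridecan-2-yl acetate | CCCCCCCCCCC[C@H](CC1=C(OC(C)=O)C(=O)C=C(OC)C1=O)OC(C)=O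
F6 | step 1 | 3-iodo-1,2,4,5-tetramethoxybenzene | COc1cc(OC)c(OC)c(I)c1OC
F7 | step 1 | (E)-tridec-1-en-1-ylboronic acid pinacol ester | CCCCCCCCCCC/C=C/B1OC(C)(C)C(C)(C)O1
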